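**Plan**
- Retrosynthesis: the C4 formyl group is masked as a diethyl acetal. The cyclopentenone is cut at C2=C3 (aldol) to give 1,2-diacylbenzene 20. The benzene ring is then cut at C3a–C7a and C4–C5 ([4+2]) to give dienone 13 and ynone 18.
- Enabling feature: in the benzene ring (C3a, C4, C5, C6, C7, C7a) the guaiazulenyl donor sits on C6, between C5–H and C7–CH3, and C7a carries the C1 carbonyl. C5=C6–C7=C7a is therefore a 1-acyl-2-methyl-3-azulenyl diene polarised towards C5. C3a≡C4 is an alkyne with acetyl on C3a and a masked CHO on C4.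
- Dienone 13 is cut at C6–C7 (Suzuki–Miyaura) into alkenylboronate 6 and E-iodoenone 12. Boronate 6 comes from guaiazulene by C–H alkynylation and Markovnikov hydrometalation. In 12 the C2–azulene bond comes from a ketocarbene C–H functionalisation.
- Forward order: the chain is joined at C6–C7 (step 7), the benzene ring forms (step 9), the five-membered ring forms (step 10), and the aldehyde is released (step 11).
- Stereochemistry: the target has no stereocentre. The only stereo element on the way is the E alkene C7=C7a of 13. It is set under thermodynamic control in step 4 and carried with retention through step 7. The C7a centre of 19 is erased on aromatisation.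

Key step: step 9

Remark: Gu = guaiazulen-3-yl = 5-isopropyl-3,8-dimethylazulen-1-yl; atom labels C1–C7a are those of the indenone of the target and are kept for all precursors; activated MnO2 is assumed to spare the azulene methyl groups, as it does when used to dehydrogenate hydroazulenes.

**Step 1**
Reactants: 1 guaiazulene (7-isopropyl-1,4-dimethylazulene); 2 TIPS-EBX (1-[(triisopropylsilyl)ethynyl]-1,2-benziodoxol-3(1H)-one)
Product: 3 3-[(triisopropylsilyl)ethynyl]guaiazulene
Conditions: AuCl (5 mol %), MeCN, rt, Ar, dark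
Reagents that add atoms: none
Why: Gold-catalysed electrophilic C–H alkynylation using an ethynylbenziodoxolone, a reaction documented for azulenes, strikes C3, the only free nucleophilic position of the five-membered ring of 1 (C1 carries methyl), and brings in the two carbons that become C6 and C5.

**Step 2**
Reactants: 3 3-[(triisopropylsilyl)ethynyl]guaiazulene
Product: 4 3-ethynylguaiazulene
Conditions: Bu4NF (1.1 equiv, wet THF), 0 °C
Reagents that add atoms: none
Why: Fluoride-mediated protodesilylation of an alkynylsilane, driven by the strong Si–F bond, leaves the azulene untouched, and 4 is used at once because electron-rich ethynylazulenes polymerise on storage.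

**Step 3**
Reactants: 4 3-ethynylguaiazulene
Product: 6 2-[1-(guaiazulen-3-yl)vinyl]-4,4,5,5-tetramethyl-1,3,2-dioxaborolane, via alkenylalane 5 (not isolated)
Conditions: i-Bu2AlH (1.3 equiv), Ni(dppp)Cl2 (3 mol %; dppp = 1,3-bis(diphenylphosphino)propane), THF, rt; then MeOBpin (3 equiv), 0 °C to rt; Et3N-deactivated silica
Reagents that add atoms: 2-methoxy-4,4,5,5-tetramethyl-1,3,2-dioxaborolane (MeOBpin), COB1OC(C)(C)C(C)(C)O1; diisobutylaluminium hydride, CC(C)C[AlH]CC(C)C (its aluminium stays only in 5)
Why: Nickel-catalysed Markovnikov hydroalumination of a terminal arylacetylene, in which the bidentate dppp ligand steers aluminium to the internal carbon, followed by aluminium-to-boron exchange with MeOBpin, gives the 1,1-disubstituted alkenylboronate without strong base, so the acidic C4 methyl group of the azulene is not touched.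

**Step 4**
Reactants: 7 but-2-ynoic acid
Product: 8 (E)-3-iodobut-2-enoic acid
Conditions: 57% aq. HI (1.5 equiv), sealed tube, 130 °C; crystallisation
Reagents that add atoms: hydrogen iodide, I
Why: Hydroiodination of an alkynoic acid by conjugate addition of iodide, run hot so that the kinetic Z acid equilibrates through reversible HI addition to the more stable E acid (iodine trans to CO2H), sets the alkene geometry that later turns the acyl group outward on the diene.

**Step 5**
Reactants: 8 (E)-3-iodobut-2-enoic acid; 9 (trimethylsilyl)diazomethane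
Product: 11 (E)-1-diazo-4-iodopent-3-en-2-one, via acid chloride 10 (not isolated)
Conditions: (COCl)2, DMF (cat.), CH2Cl2, 0 °C to rt, evaporate; then 9 (2 equiv), MeCN/THF, 0 °C
Reagents that add atoms: oxalyl chloride, O=C(Cl)C(=O)Cl (its chlorine stays only in 10)
Why: Acylation of a diazomethane equivalent by an acid chloride (first half of the Arndt–Eistert sequence) gives the alpha-diazoketone, the beta,beta-disubstituted alkene being too hindered for competing dipolar cycloaddition, and supplies the carbon that becomes C2.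

**Step 6**
Reactants: 1 guaiazulene; 11 (E)-1-diazo-4-iodopent-3-en-2-one
Product: 12 (E)-1-(guaiazulen-3-yl)-4-iodopent-3-en-2-one
Conditions: (IPr)AuCl (2 mol %; IPr = 1,3-bis(2,6-diisopropylphenyl)imidazol-2-ylidene), NaB[3,5-(CF3)2C6H3]4 (2 mol %), 1 (2 equiv), CH2Cl2, rt, 11 added slowly by syringe pump
Reagents that add atoms: none
Why: Metal-carbene C–H functionalisation of an azulene by an acceptor diazocarbonyl compound: the electrophilic gold carbene formed from 11 by loss of N2 is attacked by C3 of 1 in a Friedel–Crafts-like manner and proton transfer restores the azulene, slow addition and excess 1 suppressing carbene dimerisation, while the iodine, trans to the acyl group, cannot reach the carbene carbon.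

**Step 7**
Reactants: 6 2-[1-(guaiazulen-3-yl)vinyl]-4,4,5,5-tetramethyl-1,3,2-dioxaborolane; 12 (E)-1-(guaiazulen-3-yl)-4-iodopent-3-en-2-one
Product: 13 (E)-1,5-bis(guaiazulen-3-yl)-4-methylhexa-3,5-dien-2-one
Conditions: Pd(OAc)2 (5 mol %), SPhos (10 mol %), K3PO4 (2 equiv), THF/H2O 10:1, 40 °C, degassed
Reagents that add atoms: none
Why: Suzuki–Miyaura coupling of an alkenylboronate and a beta-iodoenone forms C6–C7 with retention at both sp2 carbons, the activated C–I bond adding to zerovalent palladium at low temperature and the bulky SPhos ligand easing transmetalation of the hindered 1,1-disubstituted boronate, so the E geometry of 12 passes into 13.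

**Step 8**
Reactants: 14 3,3-diethoxyprop-1-yne; 15 N-methoxy-N-methylacetamide
Product: 18 5,5-diethoxypent-3-yn-2-one, via lithium acetylide 16 (not isolated), via tetrahedral lithium adduct 17 (not isolated)
Conditions: n-BuLi (1.05 equiv), THF, −78 °C; then 15, −78 to 0 °C; sat. aq. NH4Cl
Reagents that add atoms: n-butyllithium, [Li]CCCC (its lithium stays only in 16 and 17)
Why: Weinreb ketone synthesis: the lithium acetylide 16 adds once to the amide and the chelated adduct 17 holds until the quench, so no tertiary alcohol forms and the acetal is untouched.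

**Step 9**
Reactants: 13 (E)-1,5-bis(guaiazulen-3-yl)-4-methylhexa-3,5-dien-2-one; 18 5,5-diethoxypent-3-yn-2-one
Product: 20 1-[2-acetyl-3-(diethoxymethyl)-5-(guaiazulen-3-yl)-6-methylphenyl]-2-(guaiazulen-3-yl)ethan-1-one, via cyclohexa-1,4-diene adduct 19 (not isolated)
Conditions: 18 (3 equiv), BHT (cat.), toluene (1 M), sealed tube, 110 °C, Ar; cool, then activated MnO2 (15 equiv), rt to 60 °C
Reagents that add atoms: none
Why: Normal-demand Diels–Alder reaction: the s-cis diene C5=C6–C7=C7a of 13 (HOMO) adds suprafacially and asynchronously to the alkyne C3a≡C4 of 18 (LUMO), C4–C5 forming ahead of C3a–C7a, as known for 2-aryl-1,3-dienes and acetylenic ketones. The one ring formed, the six-membered carbocycle, closes by intermolecular [4+2] cycloaddition through these two bonds, and MnO2 then removes H-7a (doubly allylic and alpha to the ketone) and one H-5, so that 19 becomes the benzene 20. The only new stereocentre, C7a of 19, forms racemic and is erased by the aromatisation, so nothing has to control it. The step needs regioselectivity: the guaiazulenyl donor on C6 and the acyl acceptor on C7a both put the larger HOMO coefficient on the CH2 terminus C5, which pairs with C4, the alkyne carbon beta to the acetyl group and the site of the larger LUMO coefficient, and keeping the C4 substituent as an acetal leaves acetyl as the only acceptor. The E geometry of C7=C7a turns the acyl group outward so that the s-cis conformer is reachable, and both azulenes are substituted at their two nucleophilic five-ring positions, which shuts off Michael-type attack of an azulene on the ynone. MnO2 is chosen instead of a high-potential quinone because the latter would abstract hydride from the azulene methyl groups.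

**Step 10**
Reactants: 20 1-[2-acetyl-3-(diethoxymethyl)-5-(guaiazulen-3-yl)-6-methylphenyl]-2-(guaiazulen-3-yl)ethan-1-one
Product: 22 4-(diethoxymethyl)-2,6-bis(guaiazulen-3-yl)-3,7-dimethyl-1H-inden-1-one, via 3-hydroxyindanone aldol adduct 21 (not isolated)
Conditions: KOH (0.5 equiv), EtOH/THF, rt to 50 °C
Reagents that add atoms: none
Why: Intramolecular aldol condensation of a 1,2-diacylbenzene: the C2 methylene, flanked by the C1 ketone and the azulene, is by far the most acidic site, its enolate closes the five-membered ring by 5-exo-trig attack on the acetyl carbonyl C3, and E1cB loss of water from 21 gives the fully conjugated 2-azulenylindenone, which drains the reversible alternative closure from the acetyl methyl group, while the acetal is inert to base.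

**Step 11**
Reactants: 22 4-(diethoxymethyl)-2,6-bis(guaiazulen-3-yl)-3,7-dimethyl-1H-inden-1-one
Product: 23 2,6-bis(guaiazulen-3-yl)-3,7-dimethyl-1-oxo-1H-indene-4-carbaldehyde (CNP0222726.0)
Conditions: p-TsOH·H2O (10 mol %), acetone/H2O 10:1, rt
Reagents that add atoms: water, O
Why: Acid-catalysed hydrolysis of a benzylic diethyl acetal is fast under conditions too weakly acidic to protonate the 1,3-disubstituted azulenes irreversibly or to touch the indenone.

**Compound list**
1 | guaiazulene | Cc1ccc2c(C)ccc(C(C)C)cc1-2 | starting material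
2 | TIPS-EBX | CC(C)[Si](C#CI1OC(=O)c2ccccc12)(C(C)C)C(C)C | starting material
3 | 3-[(triisopropylsilyl)ethynyl]guaiazulene | CC(C)[Si](C#Cc1cc(C)c2cc(C(C)C)ccc(C)c1-2)(C(C)C)C(C)C | intermediate
4 | 3-ethynylguaiazulene | C#Cc1cc(C)c2cc(C(C)C)ccc(C)c1-2 | intermediate
5 | [1-(guaiazulen-3-yl)vinyl]diisobutylaluminium | C=C([Al](CC(C)C)CC(C)C)c1cc(C)c2cc(C(C)C)ccc(C)c1-2 | intermediate
6 | 2-[1-(guaiazulen-3-yl)vinyl]-4,4,5,5-tetramethyl-1,3,2-dioxaborolane | C=C(B1OC(C)(C)C(C)(C)O1)c1cc(C)c2cc(C(C)C)ccc(C)c1-2 | intermediate
7 | but-2-ynoic acid | CC#CC(=O)O | starting material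
8 | (E)-3-iodobut-2-enoic acid | C/C(I)=C\C(=O)O | intermediate
9 | (trimethylsilyl)diazomethane | C[Si](C)(C)C=[N+]=[N-] | starting material
10 | (E)-3-iodobut-2-enoyl chloride | C/C(I)=C\C(=O)Cl | intermediate
11 | (E)-1-diazo-4-iodopent-3-en-2-one | C/C(I)=C\C(=O)C=[N+]=[N-] | intermediate
12 | (E)-1-(guaiazulen-3-yl)-4-iodopent-3-en-2-one | C/C(I)=C\C(=O)Cc1cc(C)c2cc(C(C)C)ccc(C)c1-2 | intermediate
13 | (E)-1,5-bis(guaiazulen-3-yl)-4-methylhexa-3,5-dien-2-one | C=C(c1cc(C)c2cc(C(C)C)ccc(C)c1-2)/C(C)=C/C(=O)Cc1cc(C)c2cc(C(C)C)ccc(C)c1-2 | intermediate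
14 | 3,3-diethoxyprop-1-yne | C#CC(OCC)OCC | starting material
15 | N-methoxy-N-methylacetamide | CC(=O)N(C)OC | starting material
16 | lithium 3,3-diethoxyprop-1-yn-1-ide | [Li]C#CC(OCC)OCC | intermediate
17 | lithium 5,5-diethoxy-2-[methoxy(methyl)amino]pent-3-yn-2-olate | [Li]OC(C)(C#CC(OCC)OCC)N(C)OC | intermediate
18 | 5,5-diethoxypent-3-yn-2-one | CC(=O)C#CC(OCC)OCC | intermediate
19 | 1-[2-acetyl-3-(diethoxymethyl)-5-(guaiazulen-3-yl)-6-methylcyclohexa-2,5-dien-1-yl]-2-(guaiazulen-3-yl)ethan-1-one (racemic) | CC(=O)C1=C(C(OCC)OCC)CC(c2cc(C)c3cc(C(C)C)ccc(C)c2-3)=C(C)C1C(=O)Cc1cc(C)c2cc(C(C)C)ccc(C)c1-2 | intermediate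
20 | 1-[2-acetyl-3-(diethoxymethyl)-5-(guaiazulen-3-yl)-6-methylphenyl]-2-(guaiazulen-3-yl)ethan-1-one | CC(=O)c1c(C(OCC)OCC)cc(-c2cc(C)c3cc(C(C)C)ccc(C)c2-3)c(C)c1C(=O)Cc1cc(C)c2cc(C(C)C)ccc(C)c1-2 | intermediate
21 | 4-(diethoxymethyl)-2,6-bis(guaiazulen-3-yl)-3-hydroxy-3,7-dimethylindan-1-one (racemic diastereomer mixture) | CC1(O)C(c2cc(C)c3cc(C(C)C)ccc(C)c2-3)C(=O)c2c(C)c(-c3cc(C)c4cc(C(C)C)ccc(C)c3-4)cc(C(OCC)OCC)c21 | intermediate
22 | 4-(diethoxymethyl)-2,6-bis(guaiazulen-3-yl)-3,7-dimethyl-1H-inden-1-one | CC1=C(c2cc(C)c3cc(C(C)C)ccc(C)c2-3)C(=O)c2c(C)c(-c3cc(C)c4cc(C(C)C)ccc(C)c3-4)cc(C(OCC)OCC)c21 | intermediate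
23 | 2,6-bis(guaiazulen-3-yl)-3,7-dimethyl-1-oxo-1H-indene-4-carbaldehyde | CC1=C(c2cc(C)c3cc(C(C)C)ccc(C)c2-3)C(=O)c2c(C)c(-c3cc(C)c4cc(C(C)C)ccc(C)c3-4)cc(C=O)c21 | target

Total step count: 11. Longest linear sequence: 7 steps (1, 2, 3, 7, 9, 10, 11; the branch 4, 5, 6, 7, 9, 10, 11 is equally long).

**Steps most likely to fail**

**Step 9.** The cycloaddition may be too slow. The C7a acyl group lowers the diene HOMO, and the peri methyl group twists the C6 azulene out of conjugation. Thermal polymerisation of the diene, stepwise [2+2] or ene pathways, and loss of regiocontrol could then outrun ring closure.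

The fallback keeps the same two bonds but raises the diene energy by changing the oxidation level at C1. It sets out from 13 and comes back at 20. Luche reduction (NaBH4, CeCl3·7H2O, MeOH/THF, −40 °C) should give (E)-1,5-bis(guaiazulen-3-yl)-4-methylhexa-3,5-dien-2-ol F1. TBSCl and imidazole in DMF should then give its tert-butyldimethylsilyl ether F2. In F2 the 1-alkyl and 3-azulenyl groups direct the addition in the same sense. Heating F2 with 18 in toluene should give the cyclohexa-1,4-diene silyl ether F3, which activated MnO2 in the same flask should aromatise to the arene silyl ether F4. Bu4NF should free the benzylic alcohol F5, and Dess–Martin periodinane with NaHCO3 should oxidise it to 20.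

**Step 6.** Carbene dimerisation, Wolff rearrangement of the ketocarbene, or attack on the seven-membered ring may compete with C3–H functionalisation.

The fallback forms C1–C2 by a Claisen-type acylation instead. It sets out from 1, uses the acid chloride 10, and comes back at 12. The same gold catalyst with tert-butyl diazoacetate, the diazoacetate case being the documented one for guaiazulene, should give tert-butyl 2-(guaiazulen-3-yl)acetate F6. LiN(SiMe3)2 (THF, −78 °C) should convert two equivalents of it into the lithium enolate F7. Acylation with 10 should give tert-butyl (E)-2-(guaiazulen-3-yl)-5-iodo-3-oxohex-4-enoate F8. CF3CO2H in CH2Cl2 followed by gentle warming should cleave the ester and decarboxylate the keto acid to 12.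

**Step 3.** Possible failures are loss of Markovnikov selectivity, deprotonation of the alkyne by the alane, and protodemetalation of the acid-sensitive alpha-azulenylvinyl metal during the aluminium-to-boron exchange or on isolation. The basic medium of step 7 adds strain on the acidic methylene of 12.

The fallback changes both the organometallic and the union to a base-free tin route. It sets out from 4 and comes back at 13. Palladium-catalysed hydrostannation (Bu3SnH, PdCl2(PPh3)2, THF, 0 °C) should favour the internal adduct because of the hindered, peri-methyl-flanked aryl group. It should give tributyl[1-(guaiazulen-3-yl)vinyl]stannane F9 after removal of the linear isomer on Et3N-treated alumina. Stille coupling with 12 (Pd2(dba)3, AsPh3, CuI, DMF, rt) should then give 13 with retention of the E geometry.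

**Further compounds**
F1 | step 9 | (E)-1,5-bis(guaiazulen-3-yl)-4-methylhexa-3,5-dien-2-ol (racemic) | C=C(c1cc(C)c2cc(C(C)C)ccc(C)c1-2)/C(C)=C/C(O)Cc1cc(C)c2cc(C(C)C)ccc(C)c1-2
F2 | step 9 | tert-butyldimethylsilyl ether of F1 (racemic) | C=C(c1cc(C)c2cc(C(C)C)ccc(C)c1-2)/C(C)=C/C(O[Si](C)(C)C(C)(C)C)Cc1cc(C)c2cc(C(C)C)ccc(C)c1-2
F3 | step 9 | cyclohexa-1,4-diene silyl ether (racemic diastereomer mixture) | CC(=O)C1=C(C(OCC)OCC)CC(c2cc(C)c3cc(C(C)C)ccc(C)c2-3)=C(C)C1C(O[Si](C)(C)C(C)(C)C)Cc1cc(C)c2cc(C(C)C)ccc(C)c1-2
F4 | step 9 | arene silyl ether, 1-{2-[1-(tert-butyldimethylsilyloxy)-2-(guaiazulen-3-yl)ethyl]-6-(diethoxymethyl)-4-(guaiazulen-3-yl)-3-methylphenyl}ethan-1-one (racemic) | CC(=O)c1c(C(OCC)OCC)cc(-c2cc(C)c3cc(C(C)C)ccc(C)c2-3)c(C)c1C(O[Si](C)(C)C(C)(C)C)Cc1cc(C)c2cc(C(C)C)ccc(C)c1-2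
F5 | step 9 | benzylic alcohol, 1-{6-(diethoxymethyl)-4-(guaiazulen-3-yl)-2-[2-(guaiazulen-3-yl)-1-hydroxyethyl]-3-methylphenyl}ethan-1-one (racemic) | CC(=O)c1c(C(OCC)OCC)cc(-c2cc(C)c3cc(C(C)C)ccc(C)c2-3)c(C)c1C(O)Cc1cc(C)c2cc(C(C)C)ccc(C)c1-2
F6 | step 6 | tert-butyl 2-(guaiazulen-3-yl)acetate | CC(C)(C)OC(=O)Cc1cc(C)c2cc(C(C)C)ccc(C)c1-2
F7 | step 6 | lithium enolate of F6 | [Li]OC(OC(C)(C)C)=Cc1cc(C)c2cc(C(C)C)ccc(C)c1-2
F8 | step 6 | tert-butyl (E)-2-(guaiazulen-3-yl)-5-iodo-3-oxohex-4-enoate (racemic) | C/C(I)=C\C(=O)C(C(=O)OC(C)(C)C)c1cc(C)c2cc(C(C)C)ccc(C)c1-2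
F9 | step 3 | tributyl[1-(guaiazulen-3-yl)vinyl]stannane | C=C([Sn](CCCC)(CCCC)CCCC)c1cc(C)c2cc(C(C)C)ccc(C)c1-2
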